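The numbers of this flask come from no measurement; the run is a simulation.

I followed one catalyst round.

    reagent + free catalyst → catalyst intermediate A (k1 = 94.9 L mol⁻¹ s⁻¹)
    catalyst intermediate A ⇌ by-product + catalyst intermediate B (K2 = 0.826 M, k2 = 20.4 s⁻¹)
    substrate + catalyst intermediate B ⇌ catalyst intermediate C (K3 = 0.603 L mol⁻¹, k3 = 640 L mol⁻¹ s⁻¹)
    catalyst intermediate C → free catalyst + product (k4 = 447 s⁻¹)
    free catalyst → spent catalyst (k5 = 0.00257 s⁻¹)
    free catalyst ⇌ dormant form (K6 = 0.42, k6 = 0.00137 s⁻¹)
substrate 0.80 M; reagent 0.700 equiv; free catalyst 0.05 mol%
- the form that holds most of the catalyst when 50% of the substrate are converted (spent catalyst / catalyst intermediate C / catalyst intermediate A / dormant form / catalyst intermediate B / free catalyst)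
- its share of the catalyst then

**Holding ratio.** Seen from the catalyst, the scheme is a loop of stations in series. Near steady running the same flow passes each station, so each holds catalyst in proportion to its dwell time, and time drops out of the ratios. At 50% conversion I took [reagent] as 0.160 M, one reagent per product. Free catalyst was then captured at 15.2 s⁻¹, slower than catalyst intermediate A released it at 20.4 s⁻¹. Their quotient, 0.744, is the holding ratio: catalyst intermediate A per free catalyst.

**One number tested.** Counting those two stations gave free catalyst 57.3%, so the ratio named the leader but needed help with the share. By-product, with [by-product] near 0.400 M, returned catalyst intermediate B to catalyst intermediate A at 9.88 s⁻¹. Catalyst intermediate B went onward through catalyst intermediate C at a net 75.9 s⁻¹. That raised the ratio to 0.841. Per free catalyst I also counted 0.200 of catalyst intermediate B and 0.0340 of catalyst intermediate C. Over 1.70 min, I estimated the loss steps at 0.261 of spent catalyst and 0.139 of dormant form per free catalyst. My resting state was free catalyst, at 40.4%.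

**The forecast.** It named free catalyst at 42%, slightly higher than my share, with capture “slightly slower than the release from intermediate A”.

**The simulation.** It gave free catalyst at 42.2%, ahead of catalyst intermediate A at 35.5%.

**Waiting catalyst.** In this flask, the holding ratio, scaled to [reagent] at 0.400 min, was 2.05, beside a reading of catalyst intermediate A over free catalyst of 2.10. Catalyst intermediate A led then, and it lost the lead as reagent fell. Waiting as free catalyst exposed the catalyst to loss: with the passage of free catalyst into spent catalyst left out, the apparent order in reagent went from 2.0 to 1.8.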